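The disconnection is the bond between C4 of the central ring (C1 = C–OMe, C3 = C–OH) and the CH2 that carries the 4-hydroxyphenyl ring. The key step exploits the fact that C4 is ortho to C5, whose two-carbon bridge leads to the 2-hydroxyphenyl ring. A hydroxyl on the bridge carbon bonded to that outer ring captures a 4-oxygenated benzaldehyde, and an acid-promoted oxa-Pictet–Spengler closure then makes the C4–C and O–C bonds together. This gives a 1,3-diarylisochroman whose ring oxygen is later excised by hydrogenolysis. The precursor is a racemic 1,2-diarylethanol with both phenols masked as mesylates; the aldehyde is mesylated as well.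

Key step: step 6

Remark on the chemistry: the target has no stereocentre and is achiral, so its SMILES defines one compound and no asymmetric step is needed. The carbinol and isochroman intermediates are carried as racemates or diastereomer mixtures, and their stereocentres are removed by the hydrogenolysis. Ms = methanesulfonyl throughout.

Step 1
Reactants: 1 methyl 3-hydroxy-5-methoxybenzoate
Product: 2 3-(hydroxymethyl)-5-methoxyphenol
Conditions: LiAlH4, THF, 0 °C to reflux; then H2O, aq. NaOH
Reagents that add atoms: none
Why: Ester reduction by LiAlH4 (hydride addition–elimination, then a second hydride addition) proceeds on the phenoxide formed in situ, and the aryl methyl ether is inert, so the benzylic alcohol is the only product to expect.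

Step 2
Reactants: 2 3-(hydroxymethyl)-5-methoxyphenol
Product: 4 3-(chloromethyl)-5-methoxyphenyl methanesulfonate, via benzylic bis-mesylate 3 (not isolated)
Conditions: MsCl, i-Pr2NEt, CH2Cl2, 0 °C; then LiCl, DMF, rt
Reagents that add atoms: methanesulfonyl chloride CS(=O)(=O)Cl; lithium chloride [Li+].[Cl-]
Why: O-Sulfonylation of both hydroxyl groups is followed by SN2 displacement of the reactive benzylic mesylate by chloride, whereas the aryl mesylate cannot be displaced at sp2 carbon and the hindered amine avoids N-benzylation.

Step 3
Reactants: 5 salicylaldehyde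
Product: 6 2-formylphenyl methanesulfonate
Conditions: MsCl, Et3N, CH2Cl2, 0 °C
Reagents that add atoms: methanesulfonyl chloride CS(=O)(=O)Cl
Why: Phenol O-sulfonylation gives a mesylate that tolerates organozinc reagents, strong acid and hydrogenation and that, as a poor donor, should later keep the neighbouring benzylic alcohol from ionising.

Step 4
Reactants: 4 3-(chloromethyl)-5-methoxyphenyl methanesulfonate; 6 2-formylphenyl methanesulfonate
Product: 8 rac-1-[2-(mesyloxy)phenyl]-2-[3-methoxy-5-(mesyloxy)phenyl]ethanol, via benzylic zinc chloride 7 (not isolated)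
Conditions: Zn dust, LiCl, THF, 25 °C; then 6, 0 °C to rt; aq. NH4Cl
Reagents that add atoms: none
Why: LiCl-promoted oxidative insertion of zinc into the benzylic C–Cl bond gives a benzylic zinc chloride that adds 1,2 to the electron-poor aldehyde (organozinc carbonyl addition) without touching the aryl sulfonates; the carbinol stereocentre forms racemic, which is acceptable because step 7 removes it.

Step 5
Reactants: 9 4-hydroxybenzaldehyde
Product: 10 4-formylphenyl methanesulfonate
Conditions: MsCl, Et3N, CH2Cl2, 0 °C
Reagents that add atoms: methanesulfonyl chloride CS(=O)(=O)Cl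
Why: Phenol O-sulfonylation as in step 3; a sulfonate rather than an ether on this ring keeps the derived oxocarbenium ion electrophilic and lets all three phenols be unmasked together in step 8.

Step 6
Reactants: 8 rac-1-[2-(mesyloxy)phenyl]-2-[3-methoxy-5-(mesyloxy)phenyl]ethanol; 10 4-formylphenyl methanesulfonate
Product: 12 6-methoxy-8-(mesyloxy)-3-[2-(mesyloxy)phenyl]-1-[4-(mesyloxy)phenyl]isochroman (racemic cis/trans mixture), via hemiacetal 11 (not isolated)
Conditions: TfOH (0.5 equiv), CH2Cl2, 0 °C to rt
Reagents that add atoms: none
Why: Triflic acid condenses the alcohol with the aldehyde to the hemiacetal and ionises it to an O-alkyl oxocarbenium ion, which the central ring attacks at the carbon ortho to its CH2 tether before rearomatising; this is an oxa-Pictet–Spengler reaction (intramolecular Friedel–Crafts hydroxyalkylation), the known route from 2-arylethanols and aryl aldehydes to 1-aryl isochromans. The pyran ring closes in a 6-endo-trig mode, forming the C4–CH(aryl) and O–CH(aryl) bonds in one operation. C1 of the isochroman is a new stereocentre set relative to the racemic C3 under substrate control only, and no control is needed because step 7 deletes both centres. The selectivity required is attack at C4 (para to OMe, ortho to OMs) and not at C6 (ortho to OMe, para to OMs): both sites are flanked on two sides, so the bias must come from the stronger para than ortho donation of the methoxy group towards a weak, late-transition-state electrophile, helped by sulfonylation of the C3 oxygen, which removes its para donation into C6. C6 is still activated by the methoxy group and remains a real competitor, which is why this step carries the risk of the route; a regioisomeric isochroman would be separated here. The mesylate on the outer ring keeps its benzylic alcohol from ionising to a stilbene, and the mesylate on the aldehyde keeps the oxocarbenium ion reactive enough for the sulfonylated ring and the product ether stable to the acid.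

Step 7
Reactants: 12 6-methoxy-8-(mesyloxy)-3-[2-(mesyloxy)phenyl]-1-[4-(mesyloxy)phenyl]isochroman
Product: 14 5-methoxy-2-[4-(mesyloxy)benzyl]-3-{2-[2-(mesyloxy)phenyl]ethyl}phenyl methanesulfonate, via ring-opened benzylic alcohol 13 (not isolated)
Conditions: H2 (4 bar), 10% Pd/C, AcOH, H2SO4 (cat.), 50 °C
Reagents that add atoms: none
Why: Acid-assisted palladium hydrogenolysis of benzylic C–O bonds should cleave the doubly benzylic ether bond first and then reduce the remaining secondary benzylic alcohol under the forcing acidic conditions used for mandelic-type alcohols, while aryl mesylates, the methyl ether and the arenes are not reduced and both transient stereocentres disappear.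

Step 8
Reactants: 14 5-methoxy-2-[4-(mesyloxy)benzyl]-3-{2-[2-(mesyloxy)phenyl]ethyl}phenyl methanesulfonate
Product: 15 2-(4-hydroxybenzyl)-3-[2-(2-hydroxyphenyl)ethyl]-5-methoxyphenol
Conditions: KOH, MeOH/H2O, reflux, N2; then 1 M HCl
Reagents that add atoms: none
Why: Saponification of aryl sulfonate esters (hydroxide attack at sulfur with S–O cleavage) should liberate the three phenols, and after the hydrogenolysis no benzylic leaving group is left that could form a quinone methide in base.

Compound list
1 | methyl 3-hydroxy-5-methoxybenzoate | COC(=O)c1cc(O)cc(OC)c1 | starting material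
2 | 3-(hydroxymethyl)-5-methoxyphenol | COc1cc(O)cc(CO)c1 | intermediate
3 | 3-methoxy-5-(mesyloxy)benzyl methanesulfonate (not isolated) | COc1cc(COS(C)(=O)=O)cc(OS(C)(=O)=O)c1 | intermediate
4 | 3-(chloromethyl)-5-methoxyphenyl methanesulfonate | COc1cc(CCl)cc(OS(C)(=O)=O)c1 | intermediate
5 | salicylaldehyde | O=Cc1ccccc1O | starting material
6 | 2-formylphenyl methanesulfonate | CS(=O)(=O)Oc1ccccc1C=O | intermediate
7 | [3-methoxy-5-(mesyloxy)benzyl]zinc chloride (not isolated) | COc1cc(C[Zn]Cl)cc(OS(C)(=O)=O)c1 | intermediate
8 | rac-1-[2-(mesyloxy)phenyl]-2-[3-methoxy-5-(mesyloxy)phenyl]ethanol | COc1cc(OS(C)(=O)=O)cc(CC(O)c2ccccc2OS(C)(=O)=O)c1 | intermediate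
9 | 4-hydroxybenzaldehyde | O=Cc1ccc(O)cc1 | starting material
10 | 4-formylphenyl methanesulfonate | CS(=O)(=O)Oc1ccc(C=O)cc1 | intermediate
11 | {1-[2-(mesyloxy)phenyl]-2-[3-methoxy-5-(mesyloxy)phenyl]ethoxy}[4-(mesyloxy)phenyl]methanol, hemiacetal (not isolated; racemic diastereomer mixture) | COc1cc(OS(C)(=O)=O)cc(CC(OC(O)c2ccc(OS(C)(=O)=O)cc2)c2ccccc2OS(C)(=O)=O)c1 | intermediate
12 | 6-methoxy-8-(mesyloxy)-3-[2-(mesyloxy)phenyl]-1-[4-(mesyloxy)phenyl]isochroman (racemic cis/trans mixture) | COc1cc(OS(C)(=O)=O)c2c(c1)CC(c1ccccc1OS(C)(=O)=O)OC2c1ccc(OS(C)(=O)=O)cc1 | intermediate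
13 | rac-2-{5-methoxy-3-(mesyloxy)-2-[4-(mesyloxy)benzyl]phenyl}-1-[2-(mesyloxy)phenyl]ethanol (not isolated) | COc1cc(OS(C)(=O)=O)c(Cc2ccc(OS(C)(=O)=O)cc2)c(CC(O)c2ccccc2OS(C)(=O)=O)c1 | intermediate
14 | 5-methoxy-2-[4-(mesyloxy)benzyl]-3-{2-[2-(mesyloxy)phenyl]ethyl}phenyl methanesulfonate | COc1cc(OS(C)(=O)=O)c(Cc2ccc(OS(C)(=O)=O)cc2)c(CCc2ccccc2OS(C)(=O)=O)c1 | intermediate
15 | 2-(4-hydroxybenzyl)-3-[2-(2-hydroxyphenyl)ethyl]-5-methoxyphenol (achiral) | COc1cc(O)c(Cc2ccc(O)cc2)c(CCc2ccccc2O)c1 | target

Total step count: 8. Longest linear sequence: 6 (steps 1, 2, 4, 6, 7, 8); steps 3 and 5 are single-step side branches.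

Steps most likely to fail

Step 6. The ring closure may take place at the other ortho position of the tether (the one next to the methoxy group). It may also not take place at all, because the sulfonylated ring is a weak nucleophile, so that the reaction stalls at acetal formation or drifts to acid-promoted dehydration of the carbinol. Fallback: the C4–CH2 bond is made by halogenation and cross-coupling instead of the tethered Friedel–Crafts step. The fallback sets out from 8 and comes back to the route at 15.
- NBS in MeCN should brominate the central ring para to the methoxy group, as selective halogenating agents do with 3,5-disubstituted anisoles, giving the aryl bromide rac-2-[2-bromo-5-methoxy-3-(mesyloxy)phenyl]-1-[2-(mesyloxy)phenyl]ethanol F1.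
- Commercial 4-(benzyloxy)benzyl chloride with Zn and LiCl in THF gives [4-(benzyloxy)benzyl]zinc chloride F2.
- Negishi coupling of F1 with F2 (Pd(OAc)2, SPhos, THF, rt) tolerates the free alcohol and leaves aryl mesylates untouched. It should give rac-2-{2-[4-(benzyloxy)benzyl]-5-methoxy-3-(mesyloxy)phenyl}-1-[2-(mesyloxy)phenyl]ethanol F3.
- Hydrogenolysis under the conditions of step 7 removes the benzylic hydroxyl and the benzyl ether, giving 2-(4-hydroxybenzyl)-5-methoxy-3-{2-[2-(mesyloxy)phenyl]ethyl}phenyl methanesulfonate F4.
- KOH as in step 8 then gives 15.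

Step 7. Hydrogenolysis may stop after the doubly benzylic C–O bond, because the electron-poor mesyloxyphenyl ring slows cleavage of the second benzylic C–O bond. Fallback: deoxygenation by elimination and alkene hydrogenation. The fallback sets out from 13, isolated when hydrogen uptake stops, and comes back at 14. Burgess reagent in toluene at 60 °C should dehydrate 13 by syn-elimination, which needs no benzylic cation, to the stilbene (E)-5-methoxy-2-[4-(mesyloxy)benzyl]-3-{2-[2-(mesyloxy)phenyl]vinyl}phenyl methanesulfonate F5. Hydrogenation (H2, Pd/C, EtOAc, rt) then saturates the alkene to give 14.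

Step 2. In the one-pot procedure the benzylic mesylate may alkylate the amine base, or the chloride exchange may stay incomplete. Fallback: protect before reducing, with each operation run separately. The fallback sets out from 1 and comes back at 4. MsCl and Et3N in CH2Cl2 give methyl 3-methoxy-5-(mesyloxy)benzoate F6. DIBAL-H (CH2Cl2, −78 to 0 °C) reduces the ester without cleaving the aryl sulfonate to give 3-(hydroxymethyl)-5-methoxyphenyl methanesulfonate F7. SOCl2 (CH2Cl2, cat. DMF) then gives 4.

Further compounds
F1 | step 6 | rac-2-[2-bromo-5-methoxy-3-(mesyloxy)phenyl]-1-[2-(mesyloxy)phenyl]ethanol | COc1cc(OS(C)(=O)=O)c(Br)c(CC(O)c2ccccc2OS(C)(=O)=O)c1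
F2 | step 6 | [4-(benzyloxy)benzyl]zinc chloride | Cl[Zn]Cc1ccc(OCc2ccccc2)cc1
F3 | step 6 | rac-2-{2-[4-(benzyloxy)benzyl]-5-methoxy-3-(mesyloxy)phenyl}-1-[2-(mesyloxy)phenyl]ethanol | COc1cc(OS(C)(=O)=O)c(Cc2ccc(OCc3ccccc3)cc2)c(CC(O)c2ccccc2OS(C)(=O)=O)c1
F4 | step 6 | 2-(4-hydroxybenzyl)-5-methoxy-3-{2-[2-(mesyloxy)phenyl]ethyl}phenyl methanesulfonate | COc1cc(OS(C)(=O)=O)c(Cc2ccc(O)cc2)c(CCc2ccccc2OS(C)(=O)=O)c1
F5 | step 7 | (E)-5-methoxy-2-[4-(mesyloxy)benzyl]-3-{2-[2-(mesyloxy)phenyl]vinyl}phenyl methanesulfonate | COc1cc(OS(C)(=O)=O)c(Cc2ccc(OS(C)(=O)=O)cc2)c(/C=C/c2ccccc2OS(C)(=O)=O)c1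
F6 | step 2 | methyl 3-methoxy-5-(mesyloxy)benzoate | COC(=O)c1cc(OC)cc(OS(C)(=O)=O)c1
F7 | step 2 | 3-(hydroxymethyl)-5-methoxyphenyl methanesulfonate | COc1cc(CO)cc(OS(C)(=O)=O)c1
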